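**Retrosynthetic overview** (longipinane numbering: cyclohexenone C1(=O)–C2=C3(Me)–C4–C5–C11; cyclobutane C4–C10–C11–C5; cycloheptane C5–C6(Me2)–C7–C8–C9–C10–C11)
1. The C7 angelate and C9 acetate are cut last; the C9–OH comes directly out of the key step.
2. Key disconnection C9–C10 (cycloheptane): reductive alkene–aldehyde cyclisation of the bicyclo[3.1.1]heptenone 15. The enabling feature is the exocyclic methylidene on cyclobutane carbon C10, flanked by the bridgeheads C4 and C11 and 1,3-cis across the cyclobutane to the C5 side chain that ends in the C9 aldehyde.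
3. Cyclohexene ring: C3–C4 by gold-catalysed 6-endo-dig Conia-ene closure across the cyclobutanone, after C1–C11 by Mukaiyama aldol with but-2-ynal.
4. Cyclobutane: dichloroketene [2+2] on a terminal alkene, then diastereotopic-group-selective enolisation; C7 from iridium-catalysed tert-prenylation.
5. Ring order: cyclobutane, then cyclohexene, then cycloheptane.

Key step: step 11

The SEGPHOS enantiomer is chosen to give the 3R carbinol in step 1 and the lithium amide enantiomer to enolise toward the future C11 in step 4.

Step 1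
Reactants: 1 3-[(4-methoxyphenyl)methoxy]propan-1-ol; 2 3-methylbuta-1,2-diene
Product: 3 (3R)-1-[(4-methoxyphenyl)methoxy]-4,4-dimethylhex-5-en-3-ol
Conditions: [Ir(cod)Cl]2 (2.5 mol %), SEGPHOS (5 mol %, the enantiomer that delivers the 3R carbinol), 4-cyano-3-nitrobenzoic acid (10 mol %), Cs2CO3 (20 mol %), toluene, 60 °C
Reagents that add atoms: none
Why: Iridium-catalysed transfer-hydrogenative carbonyl tert-prenylation (reverse prenylation), in which the alcohol is dehydrogenated in situ and the allene-derived allyliridium adds through its dimethyl-substituted terminus, so that the chiral catalyst sets C7 (R) by reagent control and C6 arrives with both methyl groups and a vinyl group.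

Step 2
Reactants: 3 homoallylic alcohol
Product: 4 tert-butyldimethylsilyl ether of 3
Conditions: t-BuMe2SiOTf, 2,6-lutidine, CH2Cl2, 0 °C
Reagents that add atoms: tert-butyldimethylsilyl trifluoromethanesulfonate, CC(C)(C)[Si](C)(C)OS(=O)(=O)C(F)(F)F
Why: Silylation of the hindered neopentyl-type alcohol with the silyl triflate, which touches no stereocentre.

Step 3
Reactants: 4 silyl ether
Product: 6 3-substituted cyclobutan-1-one, via dichlorocyclobutanone 5 (not isolated)
Conditions: Cl3CCOCl, Zn–Cu couple, Et2O/DME, 23 °C, ultrasound; then Zn, AcOH, 23 °C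
Reagents that add atoms: trichloroacetyl chloride, ClC(=O)C(Cl)(Cl)Cl
Why: Thermal [2+2] cycloaddition of dichloroketene to the terminal alkene is regioselective (carbonyl carbon to the CH2 terminus) and zinc then removes both chlorines, so the cyclobutane arrives as a 3-substituted cyclobutanone (C10 as the carbonyl) whose ring carbon C5 is not yet stereogenic.

Step 4
Reactants: 6 cyclobutanone
Product: 7 triethylsilyl enol ether, (3S)-configured at the ring carbon C5
Conditions: C2-symmetric bis(1-phenylethyl)amine of the enantiomeric series that gives 7, n-BuLi, THF, −78 °C; then Et3SiCl and 6, −100 °C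
Reagents that add atoms: chlorotriethylsilane, CC[Si](Cl)(CC)CC
Why: Diastereotopic-group-selective deprotonation of a 3-substituted cyclobutanone by a C2-symmetric chiral lithium amide with in situ silyl trapping, in which the choice of the α-methylene that is enolised (the future C11) makes C5 stereogenic by reagent control.

Step 5
Reactants: 7 silyl enol ether; 8 but-2-ynal
Product: 9 2,3-trans-2-[1-(triethylsilyloxy)but-2-yn-1-yl]cyclobutanone
Conditions: Tf2NH (2 mol %), CH2Cl2, −78 °C
Reagents that add atoms: none
Why: Mukaiyama aldol addition with silyl transfer (silyl triflimide formed from Tf2NH as the Lewis acid), in which the aldehyde attacks C11 on the face anti to the bulky C5 substituent to form C1–C11 trans to it, while the C1 carbinol centre forms as an epimeric pair that is of no consequence because C1 becomes the ketone in step 10.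

Step 6
Reactants: 9 silyloxy ketone
Product: 10 tert-butyldimethylsilyl enol ether (enolised toward C4)
Conditions: LiN(i-Pr)2, THF, −78 °C; then t-BuMe2SiCl, HMPA, −78 → 0 °C
Reagents that add atoms: tert-butyldimethylsilyl chloride, CC(C)(C)[Si](C)(C)Cl
Why: Kinetic deprotonation at the unsubstituted α-methylene C4 and O-silylation give the regio-defined silyl enol ether needed for the carbocyclisation without changing a stereocentre.

Step 7
Reactants: 10 silyl enol ether
Product: 11 bicyclo[3.1.1]hept-2-en-6-one
Conditions: [(t-Bu)2(2-biphenylyl)P]Au(NCMe)SbF6 (5 mol %), CH2Cl2/MeOH 10:1, 23 °C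
Reagents that add atoms: none
Why: Gold-catalysed 6-endo-dig Conia-ene-type carbocyclisation of a silyl enol ether onto an alkyne, a reaction used for bridged bicyclic ketones, in which C4 attacks the gold-activated alkyne carbon C3 from the only face the C11 tether reaches, which sets C4 and closes the cyclohexene across the 1,3-positions of the cyclobutanone with the C5 substituent anti to the new bridge.

Step 8
Reactants: 11 bicyclic ketone
Product: 12 6-methylidene compound
Conditions: Ph3PCH3Br, KOt-Bu, toluene, 0 → 80 °C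
Reagents that add atoms: methyltriphenylphosphonium bromide, C[P+](c1ccccc1)(c1ccccc1)c1ccccc1.[Br-]
Why: Wittig methylenation of the strained cyclobutanone, which is flanked by two bridgeheads and therefore cannot enolise or epimerise.

Step 9
Reactants: 12 methylidene compound
Product: 14 diol, via primary alcohol 13 (not isolated)
Conditions: DDQ, CH2Cl2/pH 7 buffer, 0 °C; then MeOH, PPTS, 23 °C
Reagents that add atoms: none
Why: Oxidative cleavage of the 4-methoxybenzyl ether by DDQ followed by mild acid methanolysis of the allylic triethylsilyl ether, conditions under which the hindered secondary tert-butyldimethylsilyl ether at C7 should stay intact.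

Step 10
Reactants: 14 diol
Product: 15 enone aldehyde
Conditions: Dess–Martin periodinane, NaHCO3, CH2Cl2, 0 → 23 °C
Reagents that add atoms: none
Why: Dess–Martin oxidation converts the allylic C1 alcohol into the enone (which removes the epimeric centre) and the primary alcohol into the C9 aldehyde in one buffered operation.

Step 11
Reactants: 15 enone aldehyde
Product: 17 tricyclic C9 alcohol, via phenylsilyl ether 16 (not isolated)
Conditions: [N,N'-bis(3,5-di-tert-butylsalicylidene)ethane-1,2-diaminato]cobalt (10 mol %), CrCl3(THF)3 (30 mol %), PhSiH3 (2 equiv), THF, 0.005 M, 23 °C; then aq. K2CO3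
Reagents that add atoms: none
Why: Proposed new method: the cobalt hydride formed from the cobalt salen complex and PhSiH3 transfers a hydrogen atom to the CH2 terminus of the methylidene group (Markovnikov metal-hydride hydrogen-atom transfer, MHAT), the tertiary cyclobutyl radical at C10 is captured by divalent chromium, and the alkylchromium adds to the C9 aldehyde before the chromium alkoxide is silylated, which closes the catalytic cycle. The closest known reaction type is the intermolecular branch-selective cobalt/chromium reductive coupling of 1,1-disubstituted alkenes with aldehydes, together with the iron-mediated MHAT cyclisation of alkenyl ketones; new is its use for a ring closure, here a 7-exo-trig attack of C10 on the aldehyde that forms the cycloheptane C5–C6–C7–C8–C9–C10–C11. The substrate makes this good chemistry because the C10 radical is flanked by the bridgeheads C4 and C11, so it has no β-hydrogen to lose except back to the methylidene, cannot rearrange, and sits 1,3-cis across the cyclobutane to the C5 side chain that holds the aldehyde over it. The new quaternary centre C10 is fixed by the tether, since only the cyclobutane face that carries C6 can be reached, so the new methyl group ends on the side of the enone bridge. C9 is set by 1,3-anti induction from the C7 silyloxy group (non-chelated polar model), which inside the forming ring places the C9 hydroxyl trans to the C7 oxygen. The step needs chemoselectivity for the electron-rich 1,1-disubstituted alkene over the enone double bond and for the aldehyde over the enone carbonyl, both expected from the polarity of the metal hydride and the aldehyde preference of alkylchromium reagents.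

Step 12
Reactants: 17 tricyclic alcohol
Product: 18 C9 acetate
Conditions: Ac2O, DMAP, Et3N, CH2Cl2, 23 °C
Reagents that add atoms: acetic anhydride, CC(=O)OC(C)=O
Why: DMAP-catalysed acetylation of the hindered secondary C9 alcohol with retention of configuration.

Step 13
Reactants: 18 silyl ether acetate
Product: 19 C7 alcohol
Conditions: HF·pyridine, pyridine, THF, 0 → 23 °C
Reagents that add atoms: none
Why: Fluoride-mediated desilylation under buffered acidic conditions, which should free the C7 alcohol without acyl migration from the trans C9 acetate.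

Step 14
Reactants: 19 hydroxy acetate; 20 angelic acid
Product: 22 target, via mixed anhydride 21 (not isolated)
Conditions: 20, 2,4,6-trichlorobenzoyl chloride, Et3N, toluene, 23 °C; then 19, toluene, 80 °C
Reagents that add atoms: none
Why: Yamaguchi esterification through the mixed anhydride, run without a nucleophilic catalyst because this variant should acylate hindered alcohols with angelic acid without Z to E isomerisation, the C7 configuration being retained.

**Compound list**
1 | 3-[(4-methoxyphenyl)methoxy]propan-1-ol | COc1ccc(COCCCO)cc1 | starting material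
2 | 3-methylbuta-1,2-diene | CC(C)=C=C | starting material
3 | (3R)-1-[(4-methoxyphenyl)methoxy]-4,4-dimethylhex-5-en-3-ol | COc1ccc(COCC[C@@H](O)C(C)(C)C=C)cc1 | intermediate
4 | tert-butyl{[(3R)-1-[(4-methoxyphenyl)methoxy]-4,4-dimethylhex-5-en-3-yl]oxy}dimethylsilane | COc1ccc(COCC[C@@H](O[Si](C)(C)C(C)(C)C)C(C)(C)C=C)cc1 | intermediate
5 | 2,2-dichloro-3-[(3R)-3-(tert-butyldimethylsilyloxy)-5-[(4-methoxyphenyl)methoxy]-2-methylpentan-2-yl]cyclobutan-1-one, both epimers at ring C3 | COc1ccc(COCC[C@@H](O[Si](C)(C)C(C)(C)C)C(C)(C)C2CC(=O)C2(Cl)Cl)cc1 | intermediate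
6 | 3-[(3R)-3-(tert-butyldimethylsilyloxy)-5-[(4-methoxyphenyl)methoxy]-2-methylpentan-2-yl]cyclobutan-1-one | COc1ccc(COCC[C@@H](O[Si](C)(C)C(C)(C)C)C(C)(C)C2CC(=O)C2)cc1 | intermediate
7 | triethyl{[(3S)-3-[(3R)-3-(tert-butyldimethylsilyloxy)-5-[(4-methoxyphenyl)methoxy]-2-methylpentan-2-yl]cyclobut-1-en-1-yl]oxy}silane | CC[Si](CC)(CC)OC1=C[C@@H](C(C)(C)[C@@H](CCOCc2ccc(OC)cc2)O[Si](C)(C)C(C)(C)C)C1 | intermediate
8 | but-2-ynal | CC#CC=O | starting material
9 | 2,3-trans-3-[side chain as in 6]-2-[1-(triethylsilyloxy)but-2-yn-1-yl]cyclobutan-1-one, both epimers at the silyloxy carbon (future C1) | O=C1C[C@H](C(C)(C)[C@@H](CCOCc2ccc(OC)cc2)O[Si](C)(C)C(C)(C)C)[C@H]1C(O[Si](CC)(CC)CC)C#CC | intermediate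
10 | 3,4-trans-1-(tert-butyldimethylsilyloxy)-3-[side chain as in 6]-4-[1-(triethylsilyloxy)but-2-yn-1-yl]cyclobut-1-ene, both epimers at the silyloxy carbon | CC(C)(C)[Si](C)(C)OC1=C[C@H](C(C)(C)[C@@H](CCOCc2ccc(OC)cc2)O[Si](C)(C)C(C)(C)C)[C@H]1C(O[Si](CC)(CC)CC)C#CC | intermediate
11 | 2-methyl-4-(triethylsilyloxy)-7-[side chain as in 6]bicyclo[3.1.1]hept-2-en-6-one, side chain anti to the three-carbon bridge, both epimers at the silyloxy carbon | O=C1[C@H]2[C@@H](C(C)(C)[C@@H](CCOCc3ccc(OC)cc3)O[Si](C)(C)C(C)(C)C)[C@@H]1C(C)=CC2O[Si](CC)(CC)CC | intermediate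
12 | 6-methylidene analogue of 11 (C=CH2 in place of C=O) | C=C1[C@H]2[C@@H](C(C)(C)[C@@H](CCOCc3ccc(OC)cc3)O[Si](C)(C)C(C)(C)C)[C@@H]1C(C)=CC2O[Si](CC)(CC)CC | intermediate
13 | primary alcohol from 12 (4-methoxybenzyl group removed) | C=C1[C@H]2[C@@H](C(C)(C)[C@@H](CCO)O[Si](C)(C)C(C)(C)C)[C@@H]1C(C)=CC2O[Si](CC)(CC)CC | intermediate
14 | diol: 2-methyl-6-methylidene-7-[(3R)-3-(tert-butyldimethylsilyloxy)-5-hydroxy-2-methylpentan-2-yl]bicyclo[3.1.1]hept-2-en-4-ol, both carbinol epimers | C=C1[C@H]2[C@@H](C(C)(C)[C@@H](CCO)O[Si](C)(C)C(C)(C)C)[C@@H]1C(C)=CC2O | intermediate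
15 | 4-methyl-6-methylidene-7-[(3R)-3-(tert-butyldimethylsilyloxy)-2-methyl-5-oxopentan-2-yl]bicyclo[3.1.1]hept-3-en-2-one, side chain anti to the enone bridge (4R,5S,7R,11R in longipinane numbering) | C=C1[C@H]2[C@@H](C(C)(C)[C@@H](CC=O)O[Si](C)(C)C(C)(C)C)[C@@H]1C(C)=CC2=O | intermediate
16 | phenylsilyl ether of 17 at the C9 oxygen | CC(C)(C)[Si](C)(C)O[C@@H]1C[C@@H](O[SiH2]c4ccccc4)[C@@]2(C)[C@@H]3C(=O)C=C(C)[C@H]2[C@@H]3C1(C)C | intermediate
17 | (4R,5S,7R,9R,10R,11R)-7-(tert-butyldimethylsilyloxy)-9-hydroxylongipin-2-en-1-one | CC(C)(C)[Si](C)(C)O[C@@H]1C[C@@H](O)[C@@]2(C)[C@@H]3C(=O)C=C(C)[C@H]2[C@@H]3C1(C)C | intermediate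
18 | (4R,5S,7R,9R,10R,11R)-9-acetoxy-7-(tert-butyldimethylsilyloxy)longipin-2-en-1-one | CC(C)(C)[Si](C)(C)O[C@@H]1C[C@@H](OC(C)=O)[C@@]2(C)[C@@H]3C(=O)C=C(C)[C@H]2[C@@H]3C1(C)C | intermediate
19 | (4R,5S,7R,9R,10R,11R)-9-acetoxy-7-hydroxylongipin-2-en-1-one | O[C@@H]1C[C@@H](OC(C)=O)[C@@]2(C)[C@@H]3C(=O)C=C(C)[C@H]2[C@@H]3C1(C)C | intermediate
20 | angelic acid, (Z)-2-methylbut-2-enoic acid | C/C=C(/C)C(=O)O | starting material
21 | (Z)-2-methylbut-2-enoic 2,4,6-trichlorobenzoic anhydride | C/C=C(/C)C(=O)OC(=O)c1c(Cl)cc(Cl)cc1Cl | intermediate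
22 | (4R,5S,7R,9R,10R,11R)-9-acetoxy-7-[(Z)-2-methylbut-2-enoyloxy]longipin-2-en-1-one (CNP0260482.1) | C/C=C(/C)C(=O)O[C@@H]1C[C@@H](OC(C)=O)[C@@]2(C)[C@@H]3C(=O)C=C(C)[C@H]2[C@@H]3C1(C)C | target

**Totals**
Total step count: 14. Longest linear sequence: 14 steps (1 to 22); 2, 8 and 20 enter as purchased compounds.

**Steps most likely to fail**

Step 11 (proposed new method). The C10 radical may be quenched before ring closure (plain hydrogenation of the methylidene group, or hydrosilylation of the aldehyde), and facial selectivity at C9 may be poor. The fallback uses known chemistry, sets out from 11 and comes back at 17. Horner–Wadsworth–Emmons olefination of ketone 11 with diethyl [(phenylsulfonyl)methyl]phosphonate (NaH, THF) should give the vinyl sulfone F1. DDQ removes the 4-methoxybenzyl group to give the alcohol F2, and Dess–Martin oxidation gives the aldehyde F3. SmI2 (HMPA, t-BuOH, THF, −78 °C) then forms the C9 ketyl, which adds 7-exo-trig to C10, the β-carbon of the vinyl sulfone (ketyl–olefin cyclisation), to give the hydroxy sulfone F4. Sodium amalgam (Na/Hg, Na2HPO4, MeOH) removes the sulfonyl group and leaves the C10 methyl compound F5. PPTS in MeOH cleaves the triethylsilyl ether to the diol F6, and MnO2 oxidises only the allylic C1 alcohol, which gives 17.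

Step 7. Strain in the transition state of the bridging closure may let protodesilylation of the silyl enol ether or hydration of the alkyne outrun C–C bond formation. The fallback sets out from 7 and 8 and comes back at 11. Hydroiodination of 8 (NaI, AcOH) should give (Z)-3-iodobut-2-enal F7. The same silyl-transfer Mukaiyama aldol with 7 gives the iodoalkenyl cyclobutanone F8. Its zinc enolate, formed at C4 (LiN(i-Pr)2, THF, −78 °C; then ZnCl2), is closed by palladium-catalysed intramolecular α-alkenylation of the ketone (Pd2(dba)3, P(t-Bu)3, THF, 50 °C), a cross-coupling in which the ring is closed by reductive elimination and not by attack on a π-activated alkyne, to give 11.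

Step 14. The activated angelic acid may isomerise from Z to E (tiglate formation), and acylation of the hindered C7 hydroxyl may stay incomplete. The fallback sets out from 19 and comes back at 22. Esterification of 19 with 2-[bis(2,2,2-trifluoroethoxy)phosphoryl]propanoic acid (EDC, DMAP, CH2Cl2) gives the phosphonate ester F9. Still–Gennari olefination with acetaldehyde (KN(SiMe3)2, 18-crown-6, THF, −78 °C) then builds the Z-configured 2-methylbut-2-enoate on the molecule and gives 22.

Further compounds
F1 | step 11 | vinyl sulfone: 6-[(phenylsulfonyl)methylidene] analogue of 11 (alkene geometry not defined) | O=S(=O)(c4ccccc4)C=C1[C@H]2[C@@H](C(C)(C)[C@@H](CCOCc3ccc(OC)cc3)O[Si](C)(C)C(C)(C)C)[C@@H]1C(C)=CC2O[Si](CC)(CC)CC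
F2 | step 11 | primary alcohol from F1 (4-methoxybenzyl group removed) | O=S(=O)(c4ccccc4)C=C1[C@H]2[C@@H](C(C)(C)[C@@H](CCO)O[Si](C)(C)C(C)(C)C)[C@@H]1C(C)=CC2O[Si](CC)(CC)CC
F3 | step 11 | aldehyde from F2 | O=S(=O)(c4ccccc4)C=C1[C@H]2[C@@H](C(C)(C)[C@@H](CC=O)O[Si](C)(C)C(C)(C)C)[C@@H]1C(C)=CC2O[Si](CC)(CC)CC
F4 | step 11 | tricyclic hydroxy sulfone: 7-(tert-butyldimethylsilyloxy)-9-hydroxy-10-[(phenylsulfonyl)methyl]-1-(triethylsilyloxy)longipin-2-ene skeleton (C10 carries CH2SO2Ph in place of methyl) | CC(C)(C)[Si](C)(C)O[C@@H]1C[C@@H](O)[C@@]2(CS(=O)(=O)c4ccccc4)[C@@H]3C(O[Si](CC)(CC)CC)C=C(C)[C@H]2[C@@H]3C1(C)C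
F5 | step 11 | 7-(tert-butyldimethylsilyloxy)-1-(triethylsilyloxy)longipin-2-en-9-ol | CC(C)(C)[Si](C)(C)O[C@@H]1C[C@@H](O)[C@@]2(C)[C@@H]3C(O[Si](CC)(CC)CC)C=C(C)[C@H]2[C@@H]3C1(C)C
F6 | step 11 | 7-(tert-butyldimethylsilyloxy)longipin-2-ene-1,9-diol | CC(C)(C)[Si](C)(C)O[C@@H]1C[C@@H](O)[C@@]2(C)[C@@H]3C(O)C=C(C)[C@H]2[C@@H]3C1(C)C
F7 | step 7 | (Z)-3-iodobut-2-enal | O=C/C=C(/C)I
F8 | step 7 | 2,3-trans-3-[side chain as in 6]-2-[(Z)-3-iodo-1-(triethylsilyloxy)but-2-en-1-yl]cyclobutan-1-one | O=C1C[C@H](C(C)(C)[C@@H](CCOCc2ccc(OC)cc2)O[Si](C)(C)C(C)(C)C)[C@H]1C(O[Si](CC)(CC)CC)/C=C(/C)I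
F9 | step 14 | 7-O-{2-[bis(2,2,2-trifluoroethoxy)phosphoryl]propanoyl} derivative of 19 | CC(C(=O)O[C@@H]1C[C@@H](OC(C)=O)[C@@]2(C)[C@@H]3C(=O)C=C(C)[C@H]2[C@@H]3C1(C)C)P(=O)(OCC(F)(F)F)OCC(F)(F)F
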